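**Retrosynthetic overview**
Enabling feature: ring B is a catechol monoether. C8–OH sits ortho to C8a–O1, and the other ortho carbon, C4a, carries the chain C4=C3–C2Me2. The ring-B pyran plus C8–OH is therefore the aromatised valence tautomer of a 3-prenyl-1,2-benzoquinone.
Key disconnection: the O1–C2 bond, the C3=C4 unsaturation and the C8–O bond are removed together. This leads to 2-prenylphenol 9, whose only free OH steers an ortho-oxygenation.
Removing the C8 oxygen exposes a hidden C2-symmetric core. The ring-A pyran is traced to aryl 1,1-dimethylpropargyl ether 6, made from 3,3'-diprenylbiphenyl-4,4'-diol 5.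
Both prenyl groups of 5 come from a double aromatic Claisen rearrangement of bis(1,1-dimethylallyl) ether 4. 4,4'-Biphenol 1 and 3-chloro-3-methylbut-1-yne 2 supply all 27 carbons.
Ring order: the two benzene rings are bought in 1, the ring-A pyran closes in step 5, and the ring-B pyran closes last, in step 6.

Key step: step 6

Remark: chromene numbering (O1, C2, C3, C4, C4a, C5–C8, C8a) is used for both halves. Ring A is the half with the C8 prenyl group and ring B the half with the C8 hydroxyl. The target has no stereocentre, so only the alkene geometry of transient intermediates is specified.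

Step 1
Reactants: 1 biphenyl-4,4'-diol (4,4'-biphenol); 2 3-chloro-3-methylbut-1-yne
Product: 3 4,4'-bis[(2-methylbut-3-yn-2-yl)oxy]biphenyl
Conditions: 2 (2.6 equiv), K2CO3, KI (cat.), CuI (cat.), acetone, reflux
Reagents that add atoms: none
Why: Copper-catalysed Williamson-type propargylation of phenoxides with a tertiary propargyl chloride is the standard entry to aryl 1,1-dimethylpropargyl ethers, and the two equivalent OH groups of 1 react alike.

Step 2
Reactants: 3 4,4'-bis[(2-methylbut-3-yn-2-yl)oxy]biphenyl
Product: 4 4,4'-bis[(2-methylbut-3-en-2-yl)oxy]biphenyl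
Conditions: H2 (1 atm, stopped after 2 equiv), Lindlar catalyst, quinoline, EtOAc, 23 °C
Reagents that add atoms: none
Why: Lindlar semihydrogenation takes up the terminal alkynes much faster than the resulting monosubstituted alkenes on the poisoned catalyst, and the aryl ether bonds are inert.

Step 3
Reactants: 4 4,4'-bis[(2-methylbut-3-en-2-yl)oxy]biphenyl
Product: 5 3,3'-bis(3-methylbut-2-en-1-yl)biphenyl-4,4'-diol
Conditions: PhNEt2, 140 °C, Ar
Reagents that add atoms: none
Why: In two aromatic Claisen rearrangements each chair-like [3,3] shift turns a 1,1-dimethylallyl ether into a linear prenyl group on an ortho carbon (the two ortho positions of each ring are equivalent), enolisation makes each shift irreversible, and the basic solvent suppresses acid-induced loss of isoprene and chroman formation.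

Step 4
Reactants: 5 3,3'-bis(3-methylbut-2-en-1-yl)biphenyl-4,4'-diol; 2 3-chloro-3-methylbut-1-yne
Product: 6 4'-[(2-methylbut-3-yn-2-yl)oxy]-3,3'-bis(3-methylbut-2-en-1-yl)biphenyl-4-ol
Conditions: 2 (0.8 equiv), K2CO3 (1 equiv), KI (cat.), CuI (cat.), acetone, reflux; recovered 5 recycled
Reagents that add atoms: none
Why: The same copper-catalysed Williamson-type propargylation, run with a deficit of 2, should favour statistical mono-etherification of the C2-symmetric diol, with unreacted 5 recovered and the bis-ether removed by chromatography.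

Step 5
Reactants: 6 4'-[(2-methylbut-3-yn-2-yl)oxy]-3,3'-bis(3-methylbut-2-en-1-yl)biphenyl-4-ol
Product: 9 4-[2,2-dimethyl-8-(3-methylbut-2-en-1-yl)-2H-chromen-6-yl]-2-(3-methylbut-2-en-1-yl)phenol, via ring-A allenylphenol 7 (not isolated), via ring-A o-quinone methide 8 (not isolated)
Conditions: xylenes, 140 °C, Ar
Reagents that add atoms: none
Why: In the thermal aryl propargyl ether cascade a Claisen [3,3] shift to the only free ortho carbon and enolisation give 7, a [1,5]-H shift gives (Z)-8, and oxa-6π electrocyclisation closes the ring-A pyran, while the free 2-prenylphenol of the other ring is a spectator under neutral conditions.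

Step 6
Reactants: 9 4-[2,2-dimethyl-8-(3-methylbut-2-en-1-yl)-2H-chromen-6-yl]-2-(3-methylbut-2-en-1-yl)phenol
Product: 12 2,2-dimethyl-6-[2,2-dimethyl-8-(3-methylbut-2-en-1-yl)-2H-chromen-6-yl]-2H-chromen-8-ol (CNP0158232.0), via o-quinone 10 (not isolated), via hydroxy-o-quinone methide 11 (not isolated)
Conditions: IBX (1.0 equiv), DMF, 0 to 23 °C; then Et3N (1.5 equiv), 23 to 40 °C, same flask
Reagents that add atoms: IBX (2-iodoxybenzoic acid), O=C1OI(=O)(O)c2ccccc12
Why: Proposed new method: the only free phenol of 9 exchanges onto the I(V) centre of IBX, oxygen is delivered intramolecularly to the single free ortho C–H (the future C8), and collapse of the I(III) catecholate gives o-quinone 10 and 2-iodobenzoic acid; Et3N then removes a proton from the ring-B prenyl CH2 (C4), which is allylic and vinylogous through C4a=C5–C6=C7 to the new C8 carbonyl, and protonation on that oxygen gives 11. The pyran ring closes by a thermal disrotatory oxa-6π electrocyclisation of the 1-oxatriene O1=C8a–C4a=C4–C3=C2, which forms the O1–C2 bond and is driven by rearomatisation of ring B; only (Z)-11 can close, and the E isomer is fed back through the reversible tautomerisation. The closest known reaction types are the IBX ortho-oxygenation of phenols to o-quinones and the amine-induced isomerisation of prenyl-1,4-benzoquinones to 6-hydroxychromenes; new are their coupling in one flask and the use of a 1,2-quinone, whose second carbonyl ends as the C8 hydroxyl. No stereocentre is formed. Chemoselectivity rests on the need of IBX for an ArOH ligand (ring A offers only an ether, and the three alkenes are inert at room temperature), regioselectivity on the prenyl group blocking the other ortho position and the aryl group blocking the para position, and site-selective deprotonation on the fact that only the ring-B prenyl CH2 is attached to a quinone. Over-oxidation of the product phenol is avoided by using one equivalent of IBX, a four-electron oxidant here, and by adding the base only after the oxidant has been consumed.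

**Compound list**
1 | biphenyl-4,4'-diol | Oc1ccc(cc1)-c1ccc(O)cc1 | starting material
2 | 3-chloro-3-methylbut-1-yne | CC(C)(Cl)C#C | starting material
3 | 4,4'-bis[(2-methylbut-3-yn-2-yl)oxy]biphenyl | C#CC(C)(C)Oc1ccc(cc1)-c1ccc(OC(C)(C)C#C)cc1 | intermediate
4 | 4,4'-bis[(2-methylbut-3-en-2-yl)oxy]biphenyl | C=CC(C)(C)Oc1ccc(cc1)-c1ccc(OC(C)(C)C=C)cc1 | intermediate
5 | 3,3'-bis(3-methylbut-2-en-1-yl)biphenyl-4,4'-diol | CC(C)=CCc1cc(ccc1O)-c1ccc(O)c(CC=C(C)C)c1 | intermediate
6 | 4'-[(2-methylbut-3-yn-2-yl)oxy]-3,3'-bis(3-methylbut-2-en-1-yl)biphenyl-4-ol | CC(C)=CCc1cc(ccc1O)-c1ccc(OC(C)(C)C#C)c(CC=C(C)C)c1 | intermediate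
7 | 3-(3-methylbuta-1,2-dien-1-yl)-3',5-bis(3-methylbut-2-en-1-yl)biphenyl-4,4'-diol (ring-A allenylphenol) | CC(C)=CCc1cc(ccc1O)-c1cc(CC=C(C)C)c(O)c(C=C=C(C)C)c1 | intermediate
8 | (6Z)-4-[4-hydroxy-3-(3-methylbut-2-en-1-yl)phenyl]-2-(3-methylbut-2-en-1-yl)-6-(3-methylbut-2-en-1-ylidene)cyclohexa-2,4-dien-1-one (ring-A o-quinone methide) | O=C1C(CC=C(C)C)=CC(c2ccc(O)c(CC=C(C)C)c2)=C/C1=C/C=C(C)C | intermediate
9 | 4-[2,2-dimethyl-8-(3-methylbut-2-en-1-yl)-2H-chromen-6-yl]-2-(3-methylbut-2-en-1-yl)phenol | CC(C)=CCc1cc(ccc1O)-c1cc(CC=C(C)C)c2OC(C)(C)C=Cc2c1 | intermediate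
10 | 5-[2,2-dimethyl-8-(3-methylbut-2-en-1-yl)-2H-chromen-6-yl]-3-(3-methylbut-2-en-1-yl)cyclohexa-3,5-diene-1,2-dione (o-quinone) | CC(C)=CCC1=CC(=CC(=O)C1=O)c1cc(CC=C(C)C)c2OC(C)(C)C=Cc2c1 | intermediate
11 | (6Z)-4-[2,2-dimethyl-8-(3-methylbut-2-en-1-yl)-2H-chromen-6-yl]-2-hydroxy-6-(3-methylbut-2-en-1-ylidene)cyclohexa-2,4-dien-1-one (hydroxy-o-quinone methide) | O=C1C(O)=CC(c2cc(CC=C(C)C)c3OC(C)(C)C=Cc3c2)=C/C1=C/C=C(C)C | intermediate
12 | 2,2-dimethyl-6-[2,2-dimethyl-8-(3-methylbut-2-en-1-yl)-2H-chromen-6-yl]-2H-chromen-8-ol | CC(C)=CCc1cc(-c2cc(O)c3c(c2)C=CC(C)(C)O3)cc2c1OC(C)(C)C=C2 | target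

**Step count**
Total step count: 6. Longest linear sequence: 6 steps (1 to 12).

**Steps most likely to fail**

1. Step 6 (Proposed new method).
   - Risk: the quinone-to-quinone-methide tautomerisation may stall, so that the o-quinone is lost by Diels–Alder dimerisation or by cycloaddition to the electron-rich chromene alkene. The isomerisation may also start too early, which exposes the product phenol to remaining oxidant.
   - Fallback: it sets out from 9 and returns at 12. Oxygenation and ring closure are uncoupled, and the pyran is closed at the phenol level by hydride abstraction instead of through the 1,2-quinone. IBX oxidation of 9 with immediate reductive work-up (aq. Na2S2O4) should give the catechol 3-prenyl-5-(2,2-dimethyl-8-prenyl-2H-chromen-6-yl)benzene-1,2-diol F1. TBSCl and imidazole should silylate the less hindered hydroxyl, remote from the prenyl group, to give the mono-silyl ether 2-(tert-butyldimethylsilyloxy)-6-prenyl-4-(2,2-dimethyl-8-prenyl-2H-chromen-6-yl)phenol F2. DDQ in benzene, the dehydrogenative cyclisation of o-prenylphenols, should close the ring to the silyl ether 8-(tert-butyldimethylsilyloxy)-2,2-dimethyl-6-(2,2-dimethyl-8-prenyl-2H-chromen-6-yl)-2H-chromene F3. TBAF in THF then releases 12.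

2. Step 4.
   - Risk: the two equivalent phenols of 5 are not discriminated, so double etherification and low conversion erode the throughput.
   - Fallback: it sets out from 2 and returns at 9. The symmetric core is abandoned and the biaryl bond is made by cross-coupling of two differentiated halves that come from one bromophenol. Ortho-C-prenylation of sodium 4-bromophenoxide with prenyl bromide in toluene should give 4-bromo-2-prenylphenol F4. Etherification of part of it with 2 (K2CO3, KI, CuI) should give 4-bromo-1-[(2-methylbut-3-yn-2-yl)oxy]-2-prenylbenzene F5. Heating in xylenes should give 6-bromo-2,2-dimethyl-8-prenyl-2H-chromene F6. Miyaura borylation (B2pin2, Pd(dppf)Cl2, KOAc) should give the pinacol boronate 2-(2,2-dimethyl-8-prenyl-2H-chromen-6-yl)-4,4,5,5-tetramethyl-1,3,2-dioxaborolane F7. Suzuki–Miyaura coupling of this boronate with the remaining bromophenol (Pd(PPh3)4, aq. K2CO3, dioxane) leads to 9.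

3. Step 3.
   - Risk: heterolysis of the tertiary allyl ethers, with loss of isoprene, may compete with the sigmatropic shift, and it has two chances to do so in one molecule.
   - Fallback: it sets out from 1 and returns at 5. The prenyl groups are introduced by directed metalation instead of rearrangement. MOMCl and iPr2NEt should give 4,4'-bis(methoxymethoxy)biphenyl F8. Double directed ortho-lithiation (n-BuLi, TMEDA), transmetalation with CuBr·SMe2 and alkylation with prenyl bromide should give 4,4'-bis(methoxymethoxy)-3,3'-diprenylbiphenyl F9. Catalytic HCl in MeOH then removes both acetals to give 5.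

**Further compounds**
F1 | step 6 | 3-prenyl-5-(2,2-dimethyl-8-prenyl-2H-chromen-6-yl)benzene-1,2-diol | CC(C)=CCc1cc(cc(O)c1O)-c1cc(CC=C(C)C)c2OC(C)(C)C=Cc2c1
F2 | step 6 | 2-(tert-butyldimethylsilyloxy)-6-prenyl-4-(2,2-dimethyl-8-prenyl-2H-chromen-6-yl)phenol | CC(C)=CCc1cc(cc(O[Si](C)(C)C(C)(C)C)c1O)-c1cc(CC=C(C)C)c2OC(C)(C)C=Cc2c1
F3 | step 6 | 8-(tert-butyldimethylsilyloxy)-2,2-dimethyl-6-(2,2-dimethyl-8-prenyl-2H-chromen-6-yl)-2H-chromene | CC(C)=CCc1cc(-c2cc(O[Si](C)(C)C(C)(C)C)c3c(c2)C=CC(C)(C)O3)cc2c1OC(C)(C)C=C2
F4 | step 4 | 4-bromo-2-prenylphenol | CC(C)=CCc1cc(Br)ccc1O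
F5 | step 4 | 4-bromo-1-[(2-methylbut-3-yn-2-yl)oxy]-2-prenylbenzene | CC(C)=CCc1cc(Br)ccc1OC(C)(C)C#C
F6 | step 4 | 6-bromo-2,2-dimethyl-8-prenyl-2H-chromene | CC(C)=CCc1cc(Br)cc2C=CC(C)(C)Oc12
F7 | step 4 | 2-(2,2-dimethyl-8-prenyl-2H-chromen-6-yl)-4,4,5,5-tetramethyl-1,3,2-dioxaborolane | CC(C)=CCc1cc(cc2C=CC(C)(C)Oc12)B1OC(C)(C)C(C)(C)O1
F8 | step 3 | 4,4'-bis(methoxymethoxy)biphenyl | COCOc1ccc(cc1)-c1ccc(OCOC)cc1
F9 | step 3 | 4,4'-bis(methoxymethoxy)-3,3'-diprenylbiphenyl | COCOc1ccc(cc1CC=C(C)C)-c1ccc(OCOC)c(CC=C(C)C)c1
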